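**Retrosynthetic overview**

1. The target is reached by desilylation of its 11,15-bis(TBS) ether; the cyclopentane, the only ring of the target, is bought as an enone and is never formed in the route.
2. C6–C7 disconnection: the γ-hydroxy ketone array O9–C9–C8–C7–C6 is the hydrolysis–decarboxylation product of an α-acyl γ-lactone. A temporary cis-fused γ-butyrolactone ring (O9, C9, C8, C7 and one sacrificial carbonyl carbon that is absent from the target) makes C7 an enolate carbon; it is acylated by adipic half-ester chloride and the sacrificial carbon then leaves as CO2, which also frees the 9-hydroxyl.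
3. The lactone comes from face-selective reduction of a C9 ketone carrying a CH2CO2Me arm on C8; the 9α alkoxide closes the temporary lactone ring and C9 is set.
4. The keto ester comes from a three-component coupling of (R)-4-silyloxycyclopentenone (C11 bought), the alkenyl zincate derived from (S)-oct-1-yn-3-ol (C15 bought) and methyl bromoacetate; C12 and C8 are relayed from C11 in this one operation.
5. Ring order: cyclopentane present from the start; temporary lactone ring closed in step 4 and destroyed in step 5.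

Key step: step 5

Remark: locants follow prostanoic acid numbering (C1 = carboxyl carbon, C6 = ketone carbon, C8–C12 = ring), TBS = tert-butyldimethylsilyl, and the target is drawn in its open keto form, which equilibrates with the 6,9-hemiketal.

**Route**

Step 1
Reactants: 1 (S)-oct-1-yn-3-ol
Product: 2 (S)-tert-butyldimethyl(oct-1-yn-3-yloxy)silane
Conditions: TBSCl, imidazole, DMF, rt
Reagents that add atoms: tert-butyldimethylsilyl chloride (TBSCl), CC(C)(C)[Si](C)(C)Cl
Why: Silylation of a secondary alcohol with a silyl chloride and imidazole is a standard protection that touches neither the C15 stereocenter nor the terminal alkyne.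

Step 2
Reactants: 2 (S)-tert-butyldimethyl(oct-1-yn-3-yloxy)silane
Product: 4 (S,E)-tert-butyl[(1-iodooct-1-en-3-yl)oxy]dimethylsilane, via alkenylzirconocene chloride 3 (not isolated)
Conditions: Cp2Zr(H)Cl, THF, rt; then I2, 0 °C
Reagents that add atoms: iodine, [I][I]
Why: Hydrozirconation adds Zr–H syn across the terminal alkyne with zirconium on the terminal carbon, and iodinolysis of the C–Zr bond with retention (hydrometalation–halogenation) should give only the E-alkenyl iodide, the silyl ether being inert.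

Step 3
Reactants: 4 (S,E)-tert-butyl[(1-iodooct-1-en-3-yl)oxy]dimethylsilane; 5 (R)-4-(tert-butyldimethylsilyloxy)cyclopent-2-en-1-one; 6 methyl bromoacetate
Product: 10 methyl 2-[(1R,2R,3R)-3-(tert-butyldimethylsilyloxy)-2-[(1E,3S)-3-(tert-butyldimethylsilyloxy)oct-1-en-1-yl]-5-oxocyclopentyl]acetate, via alkenyllithium 7 (not isolated), via lithium alkenylzincate 8 (not isolated), via zinc enolate 9 (not isolated)
Conditions: 4, t-BuLi (2 equiv), Et2O, −78 °C; Me2Zn, THF, −78 to 0 °C; 5, −78 °C; HMPA, 6, −78 to −40 °C; aq. NH4Cl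
Reagents that add atoms: none
Why: In this three-component coupling (tandem conjugate addition–enolate alkylation) iodine–lithium exchange and transmetalation give zincate 8, whose alkenyl group adds to C12 of the enone on the face opposite the C11 silyloxy group, and the regiodefined zinc enolate 9 is alkylated at C8 by the reactive α-bromo ester on the face opposite the new C12 substituent, so the bought C11 center sets C12 and C12 sets C8 in one flask.

Step 4
Reactants: 10 methyl 2-[(1R,2R,3R)-3-(tert-butyldimethylsilyloxy)-2-[(1E,3S)-3-(tert-butyldimethylsilyloxy)oct-1-en-1-yl]-5-oxocyclopentyl]acetate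
Product: 12 (3aR,4R,5R,6aS)-5-(tert-butyldimethylsilyloxy)-4-[(1E,3S)-3-(tert-butyldimethylsilyloxy)oct-1-en-1-yl]hexahydro-2H-cyclopenta[b]furan-2-one, via lithium alkoxide 11 (not isolated)
Conditions: Li[HB(s-Bu)3] (1.1 equiv), THF, −78 to 0 °C; aq. NH4Cl; PPTS (cat.), CH2Cl2, rt if ring closure is incomplete
Reagents that add atoms: none
Why: The bulky hydride should attack the C9 ketone from the face opposite the neighbouring C8 side chain (diastereoselective ketone reduction), and the resulting 9α alkoxide, cis to the acetate arm, closes by 5-exo-trig acyl substitution to the cis-fused γ-lactone, which also removes any 9β alcohol because that isomer cannot lactonize.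

Step 5
Reactants: 12 (3aR,4R,5R,6aS)-5-(tert-butyldimethylsilyloxy)-4-[(1E,3S)-3-(tert-butyldimethylsilyloxy)oct-1-en-1-yl]hexahydro-2H-cyclopenta[b]furan-2-one; 13 methyl 6-chloro-6-oxohexanoate
Product: 17 7-[(1R,2R,3R,5S)-3-(tert-butyldimethylsilyloxy)-2-[(1E,3S)-3-(tert-butyldimethylsilyloxy)oct-1-en-1-yl]-5-hydroxycyclopentyl]-6-oxoheptanoic acid, via lactone enolate 14 (not isolated), via acyl lactone 15 (not isolated), via keto diacid 16 (not isolated)
Conditions: LiN(SiMe3)2 (2.1 equiv), THF, −78 °C; 13 (1.05 equiv), −78 to −40 °C; then LiOH, THF/H2O, 0 °C to rt; then AcOH to pH 4–5, 45 °C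
Reagents that add atoms: lithium hydroxide, [Li+].[OH-]
Why: LiN(SiMe3)2 converts the lactone into its lithium enolate 14, whose only enolizable carbon is C7, and this attacks the acid chloride of 13 (far more electrophilic than the remote methyl ester) on carbon in a crossed Claisen acylation, the second equivalent of base storing the product as the stabilized enolate of 15 so that it is not acylated again. Dilute LiOH then opens the lactone by acyl–oxygen cleavage, so O9 stays on C9 with its configuration, and also saponifies the methyl ester; at pH 4–5 the β-keto acid 16 loses CO2 through the six-membered cyclic transition state, the sacrificial lactone carbon leaves, and C7 remains as the CH2 between C8 and the new C6 ketone. The closest known reaction type is the acetoacetic ester ketone synthesis in its lactone form, the hydrolysis–decarboxylation of α-acyl-γ-butyrolactones to γ-hydroxy ketones. No ring is closed (the temporary lactone ring is opened) and no lasting stereocenter is made, since the C7 center of 15 is erased on decarboxylation and C8, C9, C11, C12 and C15 are not touched. The selectivities needed are C- over O-acylation (lithium enolate, acid chloride, low temperature), ring opening over retro-Claisen cleavage (dilute hydroxide, the keto lactone held as its enolate) and decarboxylation over re-lactonization (buffered pH 4–5, where loss of CO2 needs no acid catalysis but lactonization does).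

Step 6
Reactants: 17 7-[(1R,2R,3R,5S)-3-(tert-butyldimethylsilyloxy)-2-[(1E,3S)-3-(tert-butyldimethylsilyloxy)oct-1-en-1-yl]-5-hydroxycyclopentyl]-6-oxoheptanoic acid
Product: 18 6-keto-prostaglandin F1alpha (7-[(1R,2R,3R,5S)-3,5-dihydroxy-2-[(1E,3S)-3-hydroxyoct-1-en-1-yl]cyclopentyl]-6-oxoheptanoic acid)
Conditions: aq. HF, MeCN, 0 °C to rt
Reagents that add atoms: none
Why: Fluoride-driven cleavage of the two silyl ethers (desilylation through Si–F bond formation) in aqueous acetonitrile should leave the allylic C15 alcohol, the γ-hydroxy ketone and the acid untouched, the product being obtained as the keto form in equilibrium with its 6,9-hemiketal.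

**Compound list**

1 | (S)-oct-1-yn-3-ol | CCCCC[C@H](O)C#C | starting material
2 | (S)-tert-butyldimethyl(oct-1-yn-3-yloxy)silane | CCCCC[C@H](O[Si](C)(C)C(C)(C)C)C#C | intermediate
3 | alkenylzirconocene chloride, formed in the flask: chlorobis(cyclopentadienyl)[(1E,3S)-3-(tert-butyldimethylsilyloxy)oct-1-en-1-yl]zirconium | CCCCC[C@H](O[Si](C)(C)C(C)(C)C)/C=C/[Zr](Cl)(C1C=CC=C1)C1C=CC=C1 | intermediate
4 | (S,E)-tert-butyl[(1-iodooct-1-en-3-yl)oxy]dimethylsilane | CCCCC[C@H](O[Si](C)(C)C(C)(C)C)/C=C/I | intermediate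
5 | (R)-4-(tert-butyldimethylsilyloxy)cyclopent-2-en-1-one | O=C1C=C[C@H](O[Si](C)(C)C(C)(C)C)C1 | starting material
6 | methyl bromoacetate | COC(=O)CBr | starting material
7 | alkenyllithium, formed in the flask: [(1E,3S)-3-(tert-butyldimethylsilyloxy)oct-1-en-1-yl]lithium | CCCCC[C@H](O[Si](C)(C)C(C)(C)C)/C=C/[Li] | intermediate
8 | lithium alkenylzincate, formed in the flask: lithium [(1E,3S)-3-(tert-butyldimethylsilyloxy)oct-1-en-1-yl]dimethylzincate | [Li+].CCCCC[C@H](O[Si](C)(C)C(C)(C)C)/C=C/[Zn-](C)C | intermediate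
9 | zinc enolate, formed in the flask: lithium dimethylzinc enolate (C8=C9–O–Zn) of the conjugate adduct, alkenyl chain on C12 trans to the C11 silyloxy group | [Li+].CCCCC[C@H](O[Si](C)(C)C(C)(C)C)/C=C/[C@@H]1C=C(O[Zn-](C)C)C[C@H]1O[Si](C)(C)C(C)(C)C | intermediate
10 | methyl 2-[(1R,2R,3R)-3-(tert-butyldimethylsilyloxy)-2-[(1E,3S)-3-(tert-butyldimethylsilyloxy)oct-1-en-1-yl]-5-oxocyclopentyl]acetate | CCCCC[C@H](O[Si](C)(C)C(C)(C)C)/C=C/[C@@H]1[C@@H](CC(=O)OC)C(=O)C[C@H]1O[Si](C)(C)C(C)(C)C | intermediate
11 | lithium alkoxide, formed in the flask: lithium salt of methyl 2-[(1R,2R,3R,5S)-3-(tert-butyldimethylsilyloxy)-5-hydroxy-2-[(1E,3S)-3-(tert-butyldimethylsilyloxy)oct-1-en-1-yl]cyclopentyl]acetate | CCCCC[C@H](O[Si](C)(C)C(C)(C)C)/C=C/[C@@H]1[C@@H](CC(=O)OC)[C@@H](O[Li])C[C@H]1O[Si](C)(C)C(C)(C)C | intermediate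
12 | (3aR,4R,5R,6aS)-5-(tert-butyldimethylsilyloxy)-4-[(1E,3S)-3-(tert-butyldimethylsilyloxy)oct-1-en-1-yl]hexahydro-2H-cyclopenta[b]furan-2-one | CCCCC[C@H](O[Si](C)(C)C(C)(C)C)/C=C/[C@@H]1[C@H]2CC(=O)O[C@H]2C[C@H]1O[Si](C)(C)C(C)(C)C | intermediate
13 | methyl 6-chloro-6-oxohexanoate (adipic acid monomethyl ester chloride) | COC(=O)CCCCC(=O)Cl | starting material
14 | lactone enolate, formed in the flask: lithium enolate of 12 (C7=C(OLi)–O9) | CCCCC[C@H](O[Si](C)(C)C(C)(C)C)/C=C/[C@@H]1[C@H]2C=C(O[Li])O[C@H]2C[C@H]1O[Si](C)(C)C(C)(C)C | intermediate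
15 | acyl lactone, formed in the flask and held as its lithium enolate: lactone 12 carrying the 6-methoxy-6-oxohexanoyl group on C7 (both C7 epimers and enol) | CCCCC[C@H](O[Si](C)(C)C(C)(C)C)/C=C/[C@@H]1[C@H]2C(C(=O)CCCCC(=O)OC)C(=O)O[C@H]2C[C@H]1O[Si](C)(C)C(C)(C)C | intermediate
16 | keto diacid, formed in the flask: ring-opened 3-oxooctanedioic acid carrying the cyclopentyl group (free 9α-OH) on C2 (C7 of the target, both epimers) | CCCCC[C@H](O[Si](C)(C)C(C)(C)C)/C=C/[C@@H]1[C@@H](C(C(=O)O)C(=O)CCCCC(=O)O)[C@@H](O)C[C@H]1O[Si](C)(C)C(C)(C)C | intermediate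
17 | 7-[(1R,2R,3R,5S)-3-(tert-butyldimethylsilyloxy)-2-[(1E,3S)-3-(tert-butyldimethylsilyloxy)oct-1-en-1-yl]-5-hydroxycyclopentyl]-6-oxoheptanoic acid | CCCCC[C@H](O[Si](C)(C)C(C)(C)C)/C=C/[C@@H]1[C@@H](CC(=O)CCCCC(=O)O)[C@@H](O)C[C@H]1O[Si](C)(C)C(C)(C)C | intermediate
18 | 6-keto-prostaglandin F1alpha, 7-[(1R,2R,3R,5S)-3,5-dihydroxy-2-[(1E,3S)-3-hydroxyoct-1-en-1-yl]cyclopentyl]-6-oxoheptanoic acid | CCCCC[C@H](O)/C=C/[C@@H]1[C@@H](CC(=O)CCCCC(=O)O)[C@@H](O)C[C@H]1O | target

**Step count and risks**

Total step count: 6. Longest linear sequence: 6 (steps 1 to 6, from 1).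

Steps most likely to fail:

Step 5. What may go wrong: O-acylation of the lactone enolate, retro-Claisen loss of the new acyl group while hydroxide opens the lactone, or re-closure of the γ-hydroxy acid to the lactone outrunning the loss of CO2. The fallback makes the same C6–C7 bond by an intramolecular oxygen-to-carbon acyl shift; it sets out from the zinc enolate 9 (made from 4 and 5 as in step 3) and comes back to the route at 17. Enolate 9 would be trapped at −78 °C with monomeric formaldehyde (aldol mode of the three-component coupling) to give the hydroxymethyl ketone F1. Li[HB(s-Bu)3] at −78 °C should reduce it from the face opposite the C8 arm to the 9α diol F2, and I2/PPh3/imidazole should convert only the primary hydroxyl into the iodide F3. Acylation of the 9-hydroxyl with 13 (pyridine, DMAP) gives the iodo ester F4. SmI2 (2.2 equiv) with catalytic Fe(dbm)3 in THF should reduce the C–I bond to the alkylsamarium diiodide F5, which adds to the tethered ester carbonyl to give the bicyclic samarium hemiketalate F6 (ring O9, C9, C8, C7, C6); this opens to the hydroxy ketone methyl ester F7. Saponification of F7 with LiOH in THF/H2O gives 17.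

Step 3. What may go wrong: proton exchange between zinc enolate 9 and the alkylated ketone (enolate equilibration toward C10, β-elimination of the C11 silyloxy group, double alkylation) or bromine–zinc exchange on the bromoacetate. The fallback uses the aldol mode followed by dehydration and conjugate reduction; it sets out from 9 and comes back at 10. Enolate 9 would be trapped at −78 °C with methyl glyoxylate, an aldehyde being the fastest trap for this enolate, to give the aldol adduct F8. MsCl/Et3N gives the mesylate F9, which should lose methanesulfonate with DBU (E1cB) to the alkylidene keto ester F10. Zinc dust in AcOH should reduce the ene-1,4-dicarbonyl unit of F10, and protonation at the epimerizable C8 gives the more stable 2,3-trans ketone 10.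

Step 4. What may go wrong: incomplete facial selectivity of hydride delivery at C9, or over-reduction of the newly formed lactone to the lactol. The fallback is stereoconvergent; it sets out from 10 and comes back at 12. NaBH4 in MeOH at −20 °C would reduce only the ketone; the 9α alcohol lactonizes to 12, and the 9β hydroxy ester F11, which cannot lactonize, is separated. LiOH gives the 9β hydroxy acid F12, and lactonization under Mitsunobu conditions (PPh3, diisopropyl azodicarboxylate) displaces the activated C9 oxygen with inversion to give the same cis-fused lactone 12.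

Further compounds
F1 | step 5 | (2S,3R,4R)-4-(tert-butyldimethylsilyloxy)-3-[(1E,3S)-3-(tert-butyldimethylsilyloxy)oct-1-en-1-yl]-2-(hydroxymethyl)cyclopentan-1-one | CCCCC[C@H](O[Si](C)(C)C(C)(C)C)/C=C/[C@@H]1[C@@H](CO)C(=O)C[C@H]1O[Si](C)(C)C(C)(C)C
F2 | step 5 | (1S,2S,3R,4R)-4-(tert-butyldimethylsilyloxy)-3-[(1E,3S)-3-(tert-butyldimethylsilyloxy)oct-1-en-1-yl]-2-(hydroxymethyl)cyclopentan-1-ol | CCCCC[C@H](O[Si](C)(C)C(C)(C)C)/C=C/[C@@H]1[C@@H](CO)[C@@H](O)C[C@H]1O[Si](C)(C)C(C)(C)C
F3 | step 5 | (1S,2R,3R,4R)-4-(tert-butyldimethylsilyloxy)-3-[(1E,3S)-3-(tert-butyldimethylsilyloxy)oct-1-en-1-yl]-2-(iodomethyl)cyclopentan-1-ol | CCCCC[C@H](O[Si](C)(C)C(C)(C)C)/C=C/[C@@H]1[C@@H](CI)[C@@H](O)C[C@H]1O[Si](C)(C)C(C)(C)C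
F4 | step 5 | (1S,2R,3R,4R)-4-(tert-butyldimethylsilyloxy)-3-[(1E,3S)-3-(tert-butyldimethylsilyloxy)oct-1-en-1-yl]-2-(iodomethyl)cyclopentyl methyl hexanedioate | CCCCC[C@H](O[Si](C)(C)C(C)(C)C)/C=C/[C@@H]1[C@@H](CI)[C@@H](OC(=O)CCCCC(=O)OC)C[C@H]1O[Si](C)(C)C(C)(C)C
F5 | step 5 | alkylsamarium diiodide derived from F4 (C7–SmI2, ester on O9 intact) | CCCCC[C@H](O[Si](C)(C)C(C)(C)C)/C=C/[C@@H]1[C@@H](C[Sm](I)I)[C@@H](OC(=O)CCCCC(=O)OC)C[C@H]1O[Si](C)(C)C(C)(C)C
F6 | step 5 | bicyclic samarium hemiketalate (cis-fused 2-oxabicyclo[3.3.0]octane, C6 carrying OSmI2 and the ester chain) | CCCCC[C@H](O[Si](C)(C)C(C)(C)C)/C=C/[C@@H]1[C@H]2CC(O[Sm](I)I)(CCCCC(=O)OC)O[C@H]2C[C@H]1O[Si](C)(C)C(C)(C)C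
F7 | step 5 | methyl 7-[(1R,2R,3R,5S)-3-(tert-butyldimethylsilyloxy)-2-[(1E,3S)-3-(tert-butyldimethylsilyloxy)oct-1-en-1-yl]-5-hydroxycyclopentyl]-6-oxoheptanoate | CCCCC[C@H](O[Si](C)(C)C(C)(C)C)/C=C/[C@@H]1[C@@H](CC(=O)CCCCC(=O)OC)[C@@H](O)C[C@H]1O[Si](C)(C)C(C)(C)C
F8 | step 3 | aldol adduct of 9 with methyl glyoxylate: keto ester 10 carrying a hydroxyl on C7 (both C7 epimers) | CCCCC[C@H](O[Si](C)(C)C(C)(C)C)/C=C/[C@@H]1[C@@H](C(O)C(=O)OC)C(=O)C[C@H]1O[Si](C)(C)C(C)(C)C
F9 | step 3 | methanesulfonate of F8 | CCCCC[C@H](O[Si](C)(C)C(C)(C)C)/C=C/[C@@H]1[C@@H](C(OS(C)(=O)=O)C(=O)OC)C(=O)C[C@H]1O[Si](C)(C)C(C)(C)C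
F10 | step 3 | alkylidene keto ester: methyl 2-[(2R,3R)-3-(tert-butyldimethylsilyloxy)-2-[(1E,3S)-3-(tert-butyldimethylsilyloxy)oct-1-en-1-yl]-5-oxocyclopentylidene]acetate (C7=C8 geometry not fixed) | CCCCC[C@H](O[Si](C)(C)C(C)(C)C)/C=C/[C@@H]1C(=CC(=O)OC)C(=O)C[C@H]1O[Si](C)(C)C(C)(C)C
F11 | step 4 | methyl 2-[(1R,2R,3R,5R)-3-(tert-butyldimethylsilyloxy)-2-[(1E,3S)-3-(tert-butyldimethylsilyloxy)oct-1-en-1-yl]-5-hydroxycyclopentyl]acetate (9β alcohol) | CCCCC[C@H](O[Si](C)(C)C(C)(C)C)/C=C/[C@@H]1[C@@H](CC(=O)OC)[C@H](O)C[C@H]1O[Si](C)(C)C(C)(C)C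
F12 | step 4 | 2-[(1R,2R,3R,5R)-3-(tert-butyldimethylsilyloxy)-2-[(1E,3S)-3-(tert-butyldimethylsilyloxy)oct-1-en-1-yl]-5-hydroxycyclopentyl]acetic acid (9β alcohol) | CCCCC[C@H](O[Si](C)(C)C(C)(C)C)/C=C/[C@@H]1[C@@H](CC(=O)O)[C@H](O)C[C@H]1O[Si](C)(C)C(C)(C)C
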